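**Plan**
1. Retrosynthesis first cuts the bridge at the CH2–aryl bond, leaving the CH2 on the trione ring as a Mannich base. This gives butyrylfilicinic acid and 3-methylphlorobutyrophenone.
2. The filicinic ring (C1 ketone, C2 butanoyl carbon, C3, C4 bridge carbon, C5, C6 gem-dimethyl carbon) is then cut at C1–C2 and C4–C5.
3. The enabling feature: C1–C6–C5 is a symmetrical dimethylmalonyl unit without alpha-hydrogen, and C2–C3–C4 with the butanoyl group is a 1,3,5-tricarbonyl (triketide) chain. A tert-butyl ester on C4 activates the second nucleophilic carbon, fixes which carbons react, and later leaves as 2-methylpropene and CO2.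
4. Forward: acetoacetate dianion acylation gives the triketide ester; a [3+3] double Claisen acylation with dimethylmalonyl dichloride closes the carbocycle; decarboxylation and Mannich reaction follow; the separately acylated methylphloroglucinol is joined last through the bridge.
5. Stereochemistry: the target has no stereocentre, so nothing has to be set; only enol tautomers exist.

Key step: step 2

Remark: the target is taken as the homologue with two butanoyl groups; every trione is drawn as one of its rapidly interconverting enol tautomers.

Step 1
Reactants: 1 tert-butyl 3-oxobutanoate; 2 N-methoxy-N-methylbutanamide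
Product: 4 tert-butyl 3,5-dioxooctanoate, via dilithium dienolate 3 (not isolated)
Conditions: LiN(iPr)2 (2.2 equiv), THF, 0 °C; then 2, −78 °C → 0 °C; 1 M aq. HCl quench
Reagents that add atoms: none
Why: Dianion acylation of a beta-keto ester, in which the more basic terminal carbanion of 3 adds to the Weinreb amide and the chelated tetrahedral adduct collapses only on acidic work-up, so a single acylation at the methyl terminus should result and no stereocentre is formed.

Step 2
Reactants: 4 tert-butyl 3,5-dioxooctanoate; 5 2,2-dimethylpropanedioyl dichloride
Product: 7 tert-butyl 5-butanoyl-2,6-dihydroxy-3,3-dimethyl-4-oxocyclohexa-1,5-diene-1-carboxylate, via acyclic acid chloride 6 (not isolated)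
Conditions: MgCl2 (2.5 equiv), Et3N (5 equiv), MeCN, 0 °C, slow simultaneous addition of 4 and 5 (0.02 M final), then rt; DMAP (0.2 equiv), 40 °C; 1 M aq. HCl work-up
Reagents that add atoms: none
Why: Proposed new method: soft enolization with MgCl2/Et3N converts both doubly activated methylenes of 4 into chelated magnesium enolates; the diketonate carbon C4 attacks one acid chloride of 5 to give 6, and the keto ester carbon C2 then attacks the second acid chloride in a 6-(enolendo)-exo-trig Dieckmann-type closure, so that the carbocycle arises by two Claisen acylations at a symmetrical dimethylmalonyl unit, a laboratory copy of the Claisen ring closure of the polyketide pathway. The closest known reaction types are the magnesium-mediated C-acylation of 1,3-dicarbonyl compounds by acid chlorides, the Effenberger cyclization of enol ethers with malonyl dichloride to cyclohexane-1,3-diones and the condensation of malonic with acetonedicarboxylic esters to phloroglucinol carboxylates; the one-pot bis-C-acylation of an open-chain 3,5-dioxo ester by a 2,2-disubstituted malonyl dichloride is the untested part. No stereocentre is formed. The step needs carbon over oxygen acylation, ring closure over chain growth and the right pair of nucleophilic carbons: magnesium chelation favours C-acylation, 5 has no alpha-hydrogen and so cannot leak through a ketene, and any enol ester or enol lactone formed is itself an acyl donor that DMAP reopens, whereas C-acylation is irreversible and ends in the doubly deprotonated, fully conjugated magnesium enolate of 7 as the thermodynamic sink. High dilution and the gem-dimethyl group of 5 favour the six-membered closure, the propyl alpha-CH2 is not enolized under these conditions, and because 5 is symmetrical no orientation problem exists.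

Step 3
Reactants: 7 tert-butyl 5-butanoyl-2,6-dihydroxy-3,3-dimethyl-4-oxocyclohexa-1,5-diene-1-carboxylate
Product: 9 2-butanoyl-3,5-dihydroxy-6,6-dimethylcyclohexa-2,4-dien-1-one (butyrylfilicinic acid), via free carboxylic acid 8 (not isolated)
Conditions: TsOH·H2O (0.1 equiv), toluene, 80 °C, N2 sweep
Reagents that add atoms: none
Why: Acid-catalysed loss of 2-methylpropene from the tert-butyl ester followed by decarboxylation of the vinylogous beta-keto acid 8 through its hydrogen-bonded enol form (the ready decarboxylation of phloroglucinol carboxylic acids), which removes the activating group and leaves the ring C–H that will carry the bridge.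

Step 4
Reactants: 10 2-methylbenzene-1,3,5-triol
Product: 11 1-(2,4,6-trihydroxy-3-methylphenyl)butan-1-one
Conditions: butanoyl chloride (1.1 equiv), AlCl3 (3.5 equiv), PhNO2–CH2Cl2, 0 °C → 50 °C; ice/aq. HCl
Reagents that add atoms: butanoyl chloride CCCC(=O)Cl
Why: Friedel–Crafts acylation at one of the two equivalent free ring carbons of the electron-rich triol, in which any aryl ester formed first is carried to the ketone by Fries rearrangement under AlCl3 and the ketone deactivates the ring against a second acylation.

Step 5
Reactants: 9 2-butanoyl-3,5-dihydroxy-6,6-dimethylcyclohexa-2,4-dien-1-one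
Product: 12 2-butanoyl-4-[(dimethylamino)methyl]-3,5-dihydroxy-6,6-dimethylcyclohexa-2,4-dien-1-one (inner salt)
Conditions: CH2(NMe2)2 (1.2 equiv), CH2Cl2, 0 °C → rt; inner salt collected by filtration
Reagents that add atoms: N,N,N′,N′-tetramethylmethanediamine CN(C)CN(C)C
Why: Mannich reaction in which the acidic vinylogous acid 9 protonates the aminal to release the methyleneiminium ion, which is captured at C4, the only nucleophilic ring C–H, while the liberated amine keeps the enone masked as its adduct.

Step 6
Reactants: 12 2-butanoyl-4-[(dimethylamino)methyl]-3,5-dihydroxy-6,6-dimethylcyclohexa-2,4-dien-1-one; 11 1-(2,4,6-trihydroxy-3-methylphenyl)butan-1-one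
Product: 14 flavaspidic acid (2-butanoyl-4-[(3-butanoyl-2,4,6-trihydroxy-5-methylphenyl)methyl]-3,5-dihydroxy-6,6-dimethylcyclohexa-2,4-dien-1-one), via methylidene trione 13 (not isolated)
Conditions: 11 (1.3 equiv), 1,4-dioxane, 70 °C, slow addition of 12, N2 sweep; dilute aq. HCl wash
Reagents that add atoms: none
Why: Thermal retro-Michael loss of dimethylamine from the Mannich base gives the 2-methylidene-1,3-dione 13, to which the free ring carbon of 11 (between two hydroxyl groups) adds in a Friedel–Crafts-type Michael addition with rearomatization, the reaction type used to join alkylidene cyclic triones to acylphloroglucinols, and placing the CH2 on one partner only is what should secure the unsymmetrical bridge.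

**Compound list**
1 | tert-butyl 3-oxobutanoate (tert-butyl acetoacetate) | CC(=O)CC(=O)OC(C)(C)C | starting material
2 | N-methoxy-N-methylbutanamide | CCCC(=O)N(C)OC | starting material
3 | dilithium dienolate of tert-butyl 3-oxobutanoate | [Li+].[Li+].C=C([O-])C=C([O-])OC(C)(C)C | intermediate
4 | tert-butyl 3,5-dioxooctanoate | CCCC(=O)CC(=O)CC(=O)OC(C)(C)C | intermediate
5 | 2,2-dimethylpropanedioyl dichloride (dimethylmalonyl dichloride) | CC(C)(C(=O)Cl)C(=O)Cl | starting material
6 | tert-butyl 4-butanoyl-7-chloro-6,6-dimethyl-3,5,7-trioxoheptanoate | CCCC(=O)C(C(=O)CC(=O)OC(C)(C)C)C(=O)C(C)(C)C(=O)Cl | intermediate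
7 | tert-butyl 5-butanoyl-2,6-dihydroxy-3,3-dimethyl-4-oxocyclohexa-1,5-diene-1-carboxylate | CCCC(=O)C1=C(O)C(C(=O)OC(C)(C)C)=C(O)C(C)(C)C1=O | intermediate
8 | 5-butanoyl-2,6-dihydroxy-3,3-dimethyl-4-oxocyclohexa-1,5-diene-1-carboxylic acid | CCCC(=O)C1=C(O)C(C(=O)O)=C(O)C(C)(C)C1=O | intermediate
9 | 2-butanoyl-3,5-dihydroxy-6,6-dimethylcyclohexa-2,4-dien-1-one (butyrylfilicinic acid) | CCCC(=O)C1=C(O)C=C(O)C(C)(C)C1=O | intermediate
10 | 2-methylbenzene-1,3,5-triol (2-methylphloroglucinol) | Cc1c(O)cc(O)cc1O | starting material
11 | 1-(2,4,6-trihydroxy-3-methylphenyl)butan-1-one | CCCC(=O)c1c(O)c(C)c(O)cc1O | intermediate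
12 | 2-butanoyl-4-[(dimethylamino)methyl]-3,5-dihydroxy-6,6-dimethylcyclohexa-2,4-dien-1-one | CCCC(=O)C1=C(O)C(CN(C)C)=C(O)C(C)(C)C1=O | intermediate
13 | 2-butanoyl-3-hydroxy-6,6-dimethyl-4-methylidenecyclohex-2-ene-1,5-dione | CCCC(=O)C1=C(O)C(=C)C(=O)C(C)(C)C1=O | intermediate
14 | flavaspidic acid, 2-butanoyl-4-[(3-butanoyl-2,4,6-trihydroxy-5-methylphenyl)methyl]-3,5-dihydroxy-6,6-dimethylcyclohexa-2,4-dien-1-one | CCCC(=O)C1=C(O)C(Cc2c(O)c(C)c(O)c(C(=O)CCC)c2O)=C(O)C(C)(C)C1=O | target

**Summary**
Total step count: 6. Longest linear sequence: 5 steps (steps 1, 2, 3, 5, 6 from compound 1); step 4 is a one-step side branch.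

Steps most likely to fail:

Step 2 (carries the label). The ring closure may be diverted by acylation on enol oxygen that DMAP does not return to carbon, or by chain growth between two molecules instead of closure of the six-membered ring. The fallback uses known chemistry and abandons ring construction in favour of a dearomatizing C-methylation. It sets out from compound 11. Treatment with MeI (1.1 equiv) and NaOMe in MeOH at 0 °C to rt should methylate the ring carbon that already carries the methyl group. This is the geminal C-methylation of a phloroglucinol, the classical entry to filicinic acids; it turns the arene into the cyclohexadienone and gives 9 directly. The isomer methylated at the free ring carbon would be removed by chromatography. The fallback comes back to the route at compound 9, before step 5, and makes no new compound (F0).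

Step 6. The bridge may scramble by retro-Michael cleavage and recombination to the two symmetrical dimers, the methylidene trione may self-condense before it is captured, and liberated dimethylamine may condense reversibly with the acyl groups. The fallback reverses the roles of the two halves so that the arene becomes the electrophile. It sets out from compound 11, which would be aminomethylated at its free ring carbon with CH2(NMe2)2 in CH2Cl2 to give 1-[3-[(dimethylamino)methyl]-2,4,6-trihydroxy-5-methylphenyl]butan-1-one F1. Heating F1 with 9 in 1,4-dioxane should expel dimethylamine to give the ortho-quinone methide 2-butanoyl-3,5-dihydroxy-4-methyl-6-methylidenecyclohexa-2,4-dien-1-one F2. C4 of the strongly nucleophilic vinylogous acid 9 captures F2 by Michael addition. The fallback comes back to the route at compound 14.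

Step 5. Dimethylamine may be lost from the Mannich base while unreacted 9 is still present, so that the enone is captured by 9 and the symmetrical dimer forms; the inner salt may also be hard to isolate. The fallback omits the Mannich base and uses the classical alkaline methylene condensation. It sets out from compounds 9 and 11, which would be stirred with aqueous formaldehyde (1 equiv) in dilute aqueous KOH at 0 °C to rt. Compound 9 should be hydroxymethylated to 2-butanoyl-3,5-dihydroxy-4-(hydroxymethyl)-6,6-dimethylcyclohexa-2,4-dien-1-one F3, which loses water to 13 and is captured by 11. The two symmetrical dimers expected beside the product would be removed by chromatography and crystallization. The fallback comes back to the route at compound 14.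

**Further compounds**
F0 | step 2 | none | none
F1 | step 6 | 1-[3-[(dimethylamino)methyl]-2,4,6-trihydroxy-5-methylphenyl]butan-1-one | CCCC(=O)c1c(O)c(C)c(O)c(CN(C)C)c1O
F2 | step 6 | 2-butanoyl-3,5-dihydroxy-4-methyl-6-methylidenecyclohexa-2,4-dien-1-one | CCCC(=O)C1=C(O)C(C)=C(O)C(=C)C1=O
F3 | step 5 | 2-butanoyl-3,5-dihydroxy-4-(hydroxymethyl)-6,6-dimethylcyclohexa-2,4-dien-1-one | CCCC(=O)C1=C(O)C(CO)=C(O)C(C)(C)C1=O
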